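Intermediate cannot reach the full charge, since it leaves for target during its own making. How far short it stops can be read on a scale whose zero is the symmetric case: making and leaving equally fast, with the peak at 36.8 % of the charge.

the same everywhere: reagent 0.156 M

| charge | starting material | temperature | remark | time |
|---|---|---|---|---|
| zeta | 0.060 M | 80 °C | run made earlier |  |
| Saturday's | 0.12 M | 80 °C |  | 30 h |
| Monday's | 0.12 M | 55 °C |  | 30 h |
| Thursday's | 0.12 M | 30 °C |  | 30 h |

zeta run (percent of the starting material charged)

| time / h | intermediate / % | target / % | starting material / % |
|---|---|---|---|
| 0.667 | 30 | 0 | 72 |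
| 2.00 | 62 | 1 | 37 |
| 3.00 | 73 | 2 | 27 |
| 5.00 | 87 | 7 | 13 |
| 6.00 | 87 | 7 | 7 |
| 10.0 | 90 | 8 | 0 |

(scatter of a reading: 2 percentage points)

- the analysis behind the earlier runs scatters by 2 percentage points, standard deviation
- a reading or a percentage of target counts all its forms, free or not
- the earlier runs do not show what temperature does; that part of a forecast is a guess
- a reading of starting material is of its free form alone

- the flask that comes out highest in amount of intermediate, in percent of the starting material charged, or "all alike" when all lie within 1.5 percentage points (Saturday's / Monday's / Thursday's / all alike)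
- intermediate at the end, in percent of the starting material charged, Saturday's
- intermediate at the end, in percent of the starting material charged, Monday's
- intermediate at the end, in percent of the starting material charged, Thursday's

For whoever takes over the bench, the zeta run is the guide, though it shows nothing of temperature. Its 27 % of starting material at 3.00 h gives a making constant k of 0.436 h⁻¹, so a lifetime 1/k of 2.29 h. Its 8 % of target at 10.0 h, gathered from intermediate near the full charge over that time less one lifetime, gives a leaving constant L of 0.0104 h⁻¹, uncertain by a quarter.

Their ratio, the selectivity factor S = k/L, is 42.1. Far above 1 on this scale, the peak comes after about ln S lifetimes, here 3.74.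

Taking k and L as unchanged in Saturday's flask, its intermediate peaks near 8.78 h at 91.3 %. The 30 h mark lies later, so this reckoning expects 75.0 % at the end. S was read at 80 °C, so in the baths of Monday's and Thursday's flasks it is an assumption, not a reading.

The forecast gives 82 %, 76 % and 28 % for Saturday's, Monday's and Thursday's, and picks Saturday's: “Saturday's narrowly leads Monday's, uncertainly.”

    starting material → intermediate (k = 0.480 h⁻¹, Ea = 98.0 kJ mol⁻¹)
    reagent + intermediate → target (k = 0.0940 M⁻¹ h⁻¹, Ea = 81.0 kJ mol⁻¹)
    starting material + target ⇌ idle adduct, settled at all times (K = 6.90 M⁻¹, ΔH = −7.00 kJ mol⁻¹)
    crystals ⇌ target, rate k4*(cs4 - [target]) while solid is left; crystals form when [target] > cs4 (solubility = 1.20 mM, k = 4.00 h⁻¹)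
    (constants at 80 °C)

The flasks end at 70.0 % in Saturday's, 65.5 % in Monday's and 5.67 % in Thursday's, so Saturday's comes out highest. Saturday's held 83.7 % of intermediate at 15.0 h and 70.0 % at 30.0 h, a surviving share of 83.6 %, where L over that span gives 85.6 %. In Monday's flask, 32 % of starting material left at 30.0 h means a lifetime of 26.4 h, and with S held at its zeta value the peak falls near 98.6 h. Monday's intermediate stands at 65.5 % at 30.0 h and at 65.9 % at 300 h.

(The data stem from a simulated flask on assumed constants; noise was put on by code.)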